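In a one-step world the charge goes to one product, and Q ends at the whole of it. These runs show two products, so the first thing to find is how the charge divides between them.

| setting | spring | noon | flask |
|---|---|---|---|
| Z | 0.036 M | 0.036 M | 0.036 M |
| E | 9 mM | 9 mM | 9.00 mM |
| J | 36 µM | 54 µM | 72 µM |
| remark | run made earlier | run made earlier |  |
| time |  |  | 8.0 d |

- spring (time / d: Q / %, G / %): 0.625: 79.6, 12.9; 2.08: 84.4, 13.4; 4.00: 84.9, 14.1; 6.00: 85.2, 13.4; 8.00: 85.1, 13.0
- noon (time / d: Q / %, G / %): 0.625: 82.5, 13.3; 1.25: 85.1, 14.2; 2.50: 85.4, 12.9; 4.00: 85.4, 13.6; 8.00: 86.0, 14.4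

(standard deviation of a reading: 0.5 percentage points)

- in a conversion E counts as not yet reacted

- how much Q there is at 8.0 d, in percent of the Z and E together charged
- how much G there is at 8.0 d, in percent of the Z and E together charged

I replaced each levelled curve by its mean, taking the spring run from 4.00 d and the noon run from 2.50 d, and pooled them. This gave Q at 85.3% and G at 13.6%, each with a scatter of 0.2 percentage points. From these I took the G share, a selectivity: G divided by Q plus G, 13.7%. To check the error of using a mean, I went to the unfinished curves at 0.625 d, where the share was 13.9% in the spring run and 13.9% in the noon run, close to the mean.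

With [J] = 72 µM, higher than in either run, I took the flask as level by 8.0 d, and my first estimate was simply the pooled means. The weak link was the total. Q plus G averaged 98.6% in the spring run and 99.2% in the noon run, a gap of 0.60 points beside a scatter of 0.58 points for such a gap. I therefore extrapolated nothing and took the noon total, from the run nearer in [J]. Split by the share, it gave Q 85.6% and G 13.6%.

The forecast gave 85.7% Q and 13.8% G, holding that “the selectivity does not change with time or with J”.

The flask gave 85.6% Q and 13.9% G, a G share of 14.0% against my 13.7%.

    Z ⇌ E (K = 0.0810, k = 0.540 h⁻¹)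
    Z + J → J + Q (k = 6300 M⁻¹ h⁻¹)
    J + E → J + G (k = 12000 M⁻¹ h⁻¹)
    J + Q → X (k = 0.980 M⁻¹ h⁻¹)
    E ⇌ D (K = 5.00, k = 0.200 h⁻¹)

Read at 3.0 d, this flask held 85.5% Q; my share turned that into 13.6% G, and the flask held 13.9%. The half-life of Q by J + Q → X, concentrations as charged, was 410 d, longer than the 8.0 d of the run, and that step makes no difference to Q here. Yet at 8.00 d X held 99.9% of this flask's catalyst, and the share still able to turn over was 0.079%.

The readings are simulated from invented constants.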